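**Strategy.** Humulane numbering is used (C1=C2 trans-alkene, C3 bearing methylene C15, C6=C7, C10 carbinol, C11 gem-dimethyl). C1, C2, C10 and C11 are the cyclobutane carbons of (−)-caryophyllene oxide, and C2–C10 is the bond shared by its four- and nine-membered rings; the whole route rests on breaking that bond. The key step exploits the exocyclic C3=C15 alkene beside it: thiyl addition at C15 gives a cyclobutylcarbinyl radical at C3 whose β-scission merges both rings into the eleven-membered ring, while dioxygen oxygenates C10 and sulfur marks C15 for the later diene. The precursor is the commercial epoxide itself, its oxirane masking the C6=C7 E-alkene.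

Key step: step 1

Remark: names use the humulane numbering above (C14 is the methyl on C7). Elements that the route does not control and later erases are left open in the SMILES: C10 in 3 and 4, the C2=C3 geometry in 3–6, 10 and 11, sulfur in 11, C2 in 12 and 13. The C2=C3 geometry is expected to settle thermodynamically through reversible thiyl addition.

**Step 1**
Reactants: 1 (−)-caryophyllene oxide; 2 thiophenol
Product: 3 (6R,7R)-6,7-epoxy-15-(phenylsulfanyl)humul-2-en-10-yl hydroperoxide (C10 epimers)
Conditions: PhSH (1.3 equiv, syringe pump, 8 h), AIBN (0.1 equiv), 5% O2 in N2 (slow stream), PhCF3 (0.01 M in 1), 75 °C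
Reagents that add atoms: dioxygen, O=O
Why: Proposed new method: PhS• adds to the terminal C15 of the exocyclic alkene, the tertiary cyclobutylcarbinyl radical at C3 undergoes β-scission of the C2–C10 bond (C2=C3 alkene, secondary C10 radical, cyclobutane strain released), and the C10 radical is captured by O2 and then takes hydrogen from PhSH, which carries the chain. The closest known reaction types are the thiol–olefin co-oxidation of alkenes and the thiyl-radical opening of the β-pinene cyclobutane; their combination on a fused bicycle has not been shown. The eleven-membered ring arises by fragmentation of the bond common to the four- and nine-membered rings and not by a ring-closing bond formation, so no macrocyclisation entropy has to be paid. C10 becomes a stereocentre without control, which is harmless because step 2 oxidises it to the ketone, and the C2=C3 geometry is irrelevant because step 6 moves that alkene. The step needs scission of C2–C10 rather than C1–C2, secured by secondary versus primary radical formation, and scission before O2 or PhSH intercepts the C3 radical, secured by heat, high dilution, slow thiol addition, an oxygen-lean gas stream and the reversibility of thiyl addition.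

**Step 2**
Reactants: 3 hydroperoxide (C10 epimers)
Product: 5 (6R,7R)-6,7-epoxy-15-(phenylsulfanyl)humul-2-en-10-one, via C10 alcohol epimers 4 (not isolated)
Conditions: PPh3 (1.05 equiv), CH2Cl2, 0 °C; then NaHCO3, Dess–Martin periodinane (1.5 equiv), 0 °C → rt
Reagents that add atoms: none
Why: Phosphine reduction of the O–O bond followed by Dess–Martin oxidation, which leaves aryl alkyl sulfides and epoxides alone, should funnel both C10 epimers into one ketone and so erase the uncontrolled centre.

**Step 3**
Reactants: 5 ketone
Product: 6 (6R,7R,10R)-6,7-epoxy-15-(phenylsulfanyl)humul-2-en-10-ol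
Conditions: (S)-Me-CBS (0.3 equiv), catecholborane (2 equiv), toluene, −78 → −30 °C; MeOH, aq. NaOH wash
Reagents that add atoms: none
Why: Corey–Bakshi–Shibata reduction in which the quaternary C11 is the large and the C9 methylene the small ketone substituent, so that the (S)-oxazaborolidine should give the 10R carbinol by reagent control as with tert-alkyl alkyl ketones, while catecholborane at low temperature spares alkene and epoxide and any 10S material is a diastereomer removable by chromatography.

**Step 4**
Reactants: 7 vanillic acid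
Product: 8 4-acetoxy-3-methoxybenzoic acid
Conditions: Ac2O (2.2 equiv), pyridine, rt; then H2O, rt; dilute HCl work-up
Reagents that add atoms: acetic anhydride, CC(=O)OC(C)=O
Why: Phenol acetylation (the mixed anhydride at the carboxyl group is hydrolysed on work-up) installs a protecting group that should withstand peracid, phosphite, sulfurane and low-valent tungsten and leave by mild methanolysis.

**Step 5**
Reactants: 6 (10R)-alcohol; 8 4-acetoxy-3-methoxybenzoic acid
Product: 10 (6R,7R,10R)-6,7-epoxy-15-(phenylsulfanyl)humul-2-en-10-yl 4-acetoxy-3-methoxybenzoate, via 4-acetoxy-3-methoxybenzoyl chloride 9 (not isolated)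
Conditions: 8, (COCl)2, cat. DMF, CH2Cl2, 0 °C → rt, volatiles removed; then 6, Et3N, DMAP, CH2Cl2, 0 → 40 °C
Reagents that add atoms: oxalyl chloride, O=C(Cl)C(=O)Cl (supplies the chlorine of 9 only; none of its atoms remains in 10)
Why: Acid chloride formation under Vilsmeier catalysis and DMAP-catalysed acylation of the neopentylic secondary alcohol, which takes place at oxygen and therefore retains the C10 configuration.

**Step 6**
Reactants: 10 sulfide ester
Product: 13 (6R,7R,10R)-6,7-epoxy-2-hydroxyhumul-3(15)-en-10-yl 4-acetoxy-3-methoxybenzoate (C2 epimers), via allyl sulfoxide 11 (not isolated), via C2 sulfenate ester 12 (not isolated)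
Conditions: mCPBA (1.0 equiv), NaHCO3, CH2Cl2, −78 °C; aq. NaHCO3 wash, solvent exchange; then P(OMe)3, MeOH, 25–40 °C
Reagents that add atoms: mCPBA, O=C(OO)c1cccc(Cl)c1
Why: Chemoselective sulfide-to-sulfoxide oxidation followed by Mislow–Evans [2,3]-sigmatropic rearrangement, whose sulfenate is cleaved by the thiophile trimethyl phosphite, should move the alkene to C3=C15 and place oxygen on C2, the new C2 centre being left uncontrolled because step 7 removes it.

**Step 7**
Reactants: 13 allylic alcohol
Product: 14 (6R,7R,10R)-6,7-epoxyhumula-1E,3(15)-dien-10-yl 4-acetoxy-3-methoxybenzoate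
Conditions: Martin sulfurane (1.5 equiv), CH2Cl2, 0 °C → rt
Reagents that add atoms: none
Why: Martin sulfurane dehydration of a secondary allylic alcohol, in which only C1 carries β-hydrogens (C3 is sp2) so that the conjugated C1=C2/C3=C15 diene is the sole regioisomer, and anti-elimination in the eleven-membered ring should favour the less strained E alkene.

**Step 8**
Reactants: 14 diene epoxide
Product: 15 (10R)-humula-1E,3(15),6E-trien-10-yl 4-acetoxy-3-methoxybenzoate
Conditions: WCl6 (3 equiv), n-BuLi (6 equiv), THF, −78 °C → rt; then 14, rt; aq. Rochelle salt/NaHCO3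
Reagents that add atoms: none
Why: Sharpless deoxygenation with low-valent tungsten chloride, an oxygen transfer that proceeds with retention for trisubstituted epoxides and tolerates esters, so the trans-oxirane should give the E C6=C7 alkene.

**Step 9**
Reactants: 15 triene acetate
Product: 16 (10R)-humula-1E,3(15),6E-trien-10-yl 4-hydroxy-3-methoxybenzoate (target)
Conditions: K2CO3 (0.5 equiv), MeOH, 0 °C; aq. NH4Cl
Reagents that add atoms: none
Why: Transesterification of the phenyl acetate with methanol, which should be far faster than attack on the hindered, electron-rich benzoate of the neopentylic C10 alcohol and touches no stereocentre.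

**Compound list**
1 | (−)-caryophyllene oxide, (1R,4R,6R,10S) | C=C1CC[C@H]2O[C@]2(C)CC[C@@H]3[C@@H]1CC3(C)C | starting material
2 | thiophenol | Sc1ccccc1 | starting material
3 | (6R,7R)-6,7-epoxy-15-(phenylsulfanyl)humul-2-en-10-yl hydroperoxide (C10 epimers) | CC1(C)CC=C(CSc2ccccc2)CC[C@H]3O[C@]3(C)CCC1OO | intermediate
4 | (6R,7R)-6,7-epoxy-15-(phenylsulfanyl)humul-2-en-10-ol (C10 epimers) | CC1(C)CC=C(CSc2ccccc2)CC[C@H]3O[C@]3(C)CCC1O | intermediate (not isolated)
5 | (6R,7R)-6,7-epoxy-15-(phenylsulfanyl)humul-2-en-10-one | CC1(C)CC=C(CSc2ccccc2)CC[C@H]3O[C@]3(C)CCC1=O | intermediate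
6 | (6R,7R,10R)-6,7-epoxy-15-(phenylsulfanyl)humul-2-en-10-ol | c1ccccc1SCC2=CCC(C)(C)[C@H](O)CC[C@@]3(C)O[C@@H]3CC2 | intermediate
7 | vanillic acid | COc1cc(C(=O)O)ccc1O | starting material
8 | 4-acetoxy-3-methoxybenzoic acid | COc1cc(C(=O)O)ccc1OC(C)=O | intermediate
9 | 4-acetoxy-3-methoxybenzoyl chloride | COc1cc(C(Cl)=O)ccc1OC(C)=O | intermediate (not isolated)
10 | (6R,7R,10R)-6,7-epoxy-15-(phenylsulfanyl)humul-2-en-10-yl 4-acetoxy-3-methoxybenzoate | c1ccccc1SCC2=CCC(C)(C)[C@H](OC(=O)c4ccc(OC(C)=O)c(OC)c4)CC[C@@]3(C)O[C@@H]3CC2 | intermediate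
11 | (6R,7R,10R)-6,7-epoxy-15-(phenylsulfinyl)humul-2-en-10-yl 4-acetoxy-3-methoxybenzoate (sulfur epimers) | O=S(c1ccccc1)CC2=CCC(C)(C)[C@H](OC(=O)c4ccc(OC(C)=O)c(OC)c4)CC[C@@]3(C)O[C@@H]3CC2 | intermediate (not isolated)
12 | (6R,7R,10R)-6,7-epoxy-2-(phenylsulfanyloxy)humul-3(15)-en-10-yl 4-acetoxy-3-methoxybenzoate (C2 epimers) | C=C2C(OSc1ccccc1)CC(C)(C)[C@H](OC(=O)c4ccc(OC(C)=O)c(OC)c4)CC[C@@]3(C)O[C@@H]3CC2 | intermediate (not isolated)
13 | (6R,7R,10R)-6,7-epoxy-2-hydroxyhumul-3(15)-en-10-yl 4-acetoxy-3-methoxybenzoate (C2 epimers) | C=C2C(O)CC(C)(C)[C@H](OC(=O)c4ccc(OC(C)=O)c(OC)c4)CC[C@@]3(C)O[C@@H]3CC2 | intermediate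
14 | (6R,7R,10R)-6,7-epoxyhumula-1E,3(15)-dien-10-yl 4-acetoxy-3-methoxybenzoate | C=C2/C=C/C(C)(C)[C@H](OC(=O)c4ccc(OC(C)=O)c(OC)c4)CC[C@@]3(C)O[C@@H]3CC2 | intermediate
15 | (10R)-humula-1E,3(15),6E-trien-10-yl 4-acetoxy-3-methoxybenzoate | C=C1/C=C/C(C)(C)[C@H](OC(=O)c2ccc(OC(C)=O)c(OC)c2)CC/C(C)=C/CC1 | intermediate
16 | (10R)-humula-1E,3(15),6E-trien-10-yl 4-hydroxy-3-methoxybenzoate | C=C1/C=C/C(C)(C)[C@H](OC(=O)c2ccc(O)c(OC)c2)CC/C(C)=C/CC1 | target

**Step count.** Total: 9 steps. Longest linear sequence: 8 steps (steps 1–3 and 5–9, from caryophyllene oxide).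

**Steps most likely to fail**

Step 1. The C3 radical may be intercepted by dioxygen or by thiophenol before the cyclobutane opens, or the C10 peroxyl radical may cyclise onto C2=C3 when the thiol is too dilute, so the window of concentrations may be narrow. The fallback sets out from 1 and comes back at 5. It replaces the thiyl radical by a metal-hydride hydrogen atom in a Mukaiyama hydration (Co(acac)2, PhSiH3, lean O2, THF/i-PrOH, rt, Na2S2O3 work-up). This is a known radical hydration, and opening of β-pinene-type cyclobutanes under hydrogen-atom-transfer conditions is documented. The same C3 radical forms without a reversible adduct and without a fast hydrogen donor, so only the oxygen feed has to be tuned. Ring opening and reductive oxygenation should give (6R,7R)-6,7-epoxyhumul-2-en-10-ol F1, with C15 now a methyl group. Dess–Martin oxidation should give (6R,7R)-6,7-epoxyhumul-2-en-10-one F2. Ene-type allylic chlorination of the C2=C3 alkene (Ca(OCl)2, solid CO2, CH2Cl2/H2O, 0 °C) should give (6R,7R)-2-chloro-6,7-epoxyhumul-3(15)-en-10-one F3. Sodium thiophenolate (DMF, 0 °C) should then displace chloride, by SN2′ directly to 5 and by SN2 to (6R,7R)-6,7-epoxy-2-(phenylsulfanyl)humul-3(15)-en-10-one F4. The thiyl-radical 1,3-shift of allyl sulfides (cat. PhSH, AIBN, benzene, 70 °C) should drain F4 into the more substituted alkene isomer 5.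

Step 7. The activated allylic alcohol may ionise, which would open the way to SN2′ capture at C15, to participation of the transannular oxirane, or to poor E/Z control. The fallback sets out from 13 and comes back at 14. Acetylation (Ac2O, pyridine, DMAP, CH2Cl2) should give (6R,7R,10R)-2-acetoxy-6,7-epoxyhumul-3(15)-en-10-yl 4-acetoxy-3-methoxybenzoate F5. Palladium-catalysed 1,4-elimination of the allylic acetate (Pd(PPh3)4, Et3N, dioxane, 90 °C) should then give 14. The π-allyl complex over C2–C3–C15 can lose a β-hydrogen only from C1, no free cation arises, and both C2 epimers converge.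

Step 8. The Lewis-acidic tungsten chlorides may trigger transannular cyclisation of the diene onto the oxirane, or the oxygen transfer may lose its stereospecificity. The fallback sets out from 14 and comes back at 15 without a metal halide. Thiourea (MeOH, rt → 50 °C) should convert the oxirane into the thiirane with inversion at both carbons, which keeps the trans relationship, giving (6S,7S,10R)-6,7-epithiohumula-1E,3(15)-dien-10-yl 4-acetoxy-3-methoxybenzoate F6. Triphenylphosphine (toluene, 80 °C) should then remove sulfur stereospecifically to give the E alkene of 15.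

**Further compounds**
F1 | step 1 | (6R,7R)-6,7-epoxyhumul-2-en-10-ol (C10 epimers) | CC1(C)CC=C(C)CC[C@H]3O[C@]3(C)CCC1O
F2 | step 1 | (6R,7R)-6,7-epoxyhumul-2-en-10-one | CC1(C)CC=C(C)CC[C@H]3O[C@]3(C)CCC1=O
F3 | step 1 | (6R,7R)-2-chloro-6,7-epoxyhumul-3(15)-en-10-one (C2 epimers) | C=C2C(Cl)CC(C)(C)C(=O)CC[C@@]3(C)O[C@@H]3CC2
F4 | step 1 | (6R,7R)-6,7-epoxy-2-(phenylsulfanyl)humul-3(15)-en-10-one (C2 epimers) | C=C2C(Sc1ccccc1)CC(C)(C)C(=O)CC[C@@]3(C)O[C@@H]3CC2
F5 | step 7 | (6R,7R,10R)-2-acetoxy-6,7-epoxyhumul-3(15)-en-10-yl 4-acetoxy-3-methoxybenzoate (C2 epimers) | C=C2C(OC(C)=O)CC(C)(C)[C@H](OC(=O)c4ccc(OC(C)=O)c(OC)c4)CC[C@@]3(C)O[C@@H]3CC2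
F6 | step 8 | (6S,7S,10R)-6,7-epithiohumula-1E,3(15)-dien-10-yl 4-acetoxy-3-methoxybenzoate | C=C2/C=C/C(C)(C)[C@H](OC(=O)c4ccc(OC(C)=O)c(OC)c4)CC[C@]3(C)S[C@H]3CC2
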